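The numbers of this flask are made up; the result is computed.

Start with the easy step: in larch, substrate left to the uncatalysed step alone has a half-life of 2.1 min.

common to all: enzyme 9.2 µM; time 30 min
- larch: substrate 0.040 M
- ash: substrate 0.12 M
- alder: substrate 0.30 M
- cedar: substrate 1.0 M
- maple: substrate 3.0 M

    substrate + enzyme → spent catalyst (k1 = 0.080 /M/s)
    substrate → uncatalysed product (k2 = 0.0056 /s)
    substrate + enzyme → target + enzyme, rate k3*[substrate]^1.5*[enzyme]/(1 + ([substrate]/Kh3)^1.5) (Kh3 = 0.20 M, k3 = 4200 /M^1.5/s)

- [target] at the end for larch, ash, alder, cedar, maple, in this order
- the course of these numbers from the first flask to the last (falls, then rises / falls all the way / rises all the way / rises, then falls / hardly changes)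

- "hardly changes" means that all values lie within two and a half points (for a concentration: within two and a half percent of the largest)
- run time (larch): 30 min

Now follow the enzyme. The target step gives it back, so it is lost through the spent catalyst step, at 0.080 /M/s times [substrate][enzyme]. Uncatalysed product grows at 0.0056 /s times [substrate]. Divide one rate by the other and [substrate] cancels. So ln([enzyme]/charge) equals minus the kill ratio times [uncatalysed product], where the kill ratio is the first constant over the second, 14.3 /M.

Here is my reckoning for larch. First pass: suppose the whole charge of 0.040 M becomes uncatalysed product. Then you keep 56.5 % of the enzyme. But at the start, substrate splits between its two main routes in the ratio 0.79, uncatalysed over catalysed, which gives the uncatalysed route a share of 44.1 %. Put that share back in and go round again: you keep 77.7 %. I commit to a larch enzyme between these two, the first being lower. My reckoning stops there, and it gives no [target].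

The forecast gives 0.017 M, 0.056 M, 0.096 M, 0.044 M and 0.015 M, so the row rises, then falls. Its grounds: “More substrate also kills the enzyme faster”. Its exponent of 14 multiplies substrate, as my first pass does.

The simulation gives 0.0168 M, 0.0554 M, 0.0973 M, 0.0433 M and 0.0145 M, so the row rises, then falls.

Alder holds more target than any other flask, and there uncatalysed product takes 67.5 % of the substrate charged. Go round once more in larch, with its simulated 58.0 % of uncatalysed product in place of my share: the kill ratio leaves 71.8 % of the enzyme, and the larch flask holds 71.8 %. In alder, the same kill ratio of 14.3 /M on its 67.5 % leaves 5.53 % of the enzyme.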